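**Retrosynthetic overview**
1. The ring stereocentres are (5R,9R,10R), i.e. (1R,4aR,8aR) on the decalin: this is the ent-labdane series, so the target is ent-copalol hydrogen malonate (ent-labda-8(17),13E-dien-15-yl hydrogen malonate). Normal-series sclareol, manool or sclareolide would give the wrong enantiomer.
2. Disconnection 1: the C15–O ester bond, giving ent-copalol and a malonyl mono-acyl donor (Meldrum's acid).
3. Disconnection 2: ent-copalol from C15 carboxyl reduction of (−)-copalic acid, which already carries the 8(17)-exo-methylene, the 13E-olefin and all three stereocentres.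
4. No ring is formed: the trans-decalin (rings A and B) is taken intact from the chiral pool. The order of events is C15 reduction, then O-malonylation.

Assumption: (−)-copalic acid (ent-labda-8(17),13E-dien-15-oic acid, CAS 24470-48-2), sold as a research chemical and the main diterpene acid of commercial copaiba oleoresin, counts as a commercially available starting material.

**Route**

Step 1
Reactants: 1 (−)-copalic acid [(2E)-3-methyl-5-[(1R,4aR,8aR)-5,5,8a-trimethyl-2-methylidenedecahydronaphthalen-1-yl]pent-2-enoic acid; trans-decalin with 10α-Me, 5β-H, 9β-H]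
Product: 2 ent-copalol [(2E)-3-methyl-5-[(1R,4aR,8aR)-5,5,8a-trimethyl-2-methylidenedecahydronaphthalen-1-yl]pent-2-en-1-ol]
Conditions: LiAlH4 (2.5 equiv), THF, 0 °C → rt, 3 h; then H2O, 15% aq NaOH, H2O (Fieser work-up)
Reagents that add atoms: none
Why: Hydride (LiAlH4) reduction of the carboxylic acid to the primary allylic alcohol, in which the unactivated 8(17) and 13E olefins are not touched and no stereocentre is made or broken, so the (5R,9R,10R) centres and the 13E geometry come unchanged from 1.

Step 2
Reactants: 2 ent-copalol; 3 Meldrum's acid (2,2-dimethyl-1,3-dioxane-4,6-dione)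
Product: 5 ent-copalyl hydrogen malonate (target), via hemiketal ester 4 (not isolated)
Conditions: 3 (1.2 equiv), toluene, 90 °C, 4 h; SiO2 (hexanes/EtOAc, 0.5% AcOH)
Reagents that add atoms: Meldrum's acid, CC1(C)OC(=O)CC(=O)O1
Why: Acylative ring-opening of Meldrum's acid by the primary allylic alcohol (nucleophilic acyl substitution) gives the 2-hydroxypropan-2-yl ester, which loses acetone to leave the malonic half-ester; only one acyl transfer is possible, so no diester forms, and no stereocentre or olefin is involved.

**Compound list**
1 | (−)-copalic acid, ent-labda-8(17),13E-dien-15-oic acid, (2E)-3-methyl-5-[(1R,4aR,8aR)-5,5,8a-trimethyl-2-methylidenedecahydronaphthalen-1-yl]pent-2-enoic acid | C=C1CC[C@@H]2C(C)(C)CCC[C@@]2(C)[C@@H]1CC/C(C)=C/C(=O)O | starting material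
2 | ent-copalol, ent-labda-8(17),13E-dien-15-ol, (2E)-3-methyl-5-[(1R,4aR,8aR)-5,5,8a-trimethyl-2-methylidenedecahydronaphthalen-1-yl]pent-2-en-1-ol | C=C1CC[C@@H]2C(C)(C)CCC[C@@]2(C)[C@@H]1CC/C(C)=C/CO | intermediate
3 | Meldrum's acid, 2,2-dimethyl-1,3-dioxane-4,6-dione | CC1(C)OC(=O)CC(=O)O1 | starting material
4 | hemiketal ester, ent-copalyl 2-hydroxypropan-2-yl malonate | C=C1CC[C@@H]2C(C)(C)CCC[C@@]2(C)[C@@H]1CC/C(C)=C/COC(=O)CC(=O)OC(C)(C)O | intermediate (not isolated)
5 | ent-copalyl hydrogen malonate, 3-{[(2E)-3-methyl-5-[(1R,4aR,8aR)-5,5,8a-trimethyl-2-methylidenedecahydronaphthalen-1-yl]pent-2-en-1-yl]oxy}-3-oxopropanoic acid | C=C1CC[C@@H]2C(C)(C)CCC[C@@]2(C)[C@@H]1CC/C(C)=C/COC(=O)CC(=O)O | target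

**Totals**
Total step count: 2.
Longest linear sequence: 2 steps (1 → 2 → 5).

**Steps most likely to fail**
The route has only two steps, so both are ranked and there is no third step to name.

Most at risk is step 2. The product is a prenyl-type allylic ester that also carries a free malonic acid, and it is made at 90 °C. It may partly decarboxylate to ent-copalyl acetate, ionise at C15, or let the 8(17)-olefin migrate. The fallback sets out from 2 (with 3) and comes back to the route at 5, and it keeps the terpene away from heat and acid. Meldrum's acid 3 is first opened with 2-(trimethylsilyl)ethanol (toluene, 90 °C) to give 2-(trimethylsilyl)ethyl hydrogen malonate F1. This acid is coupled with 2 under Steglich conditions (EDC·HCl, cat. DMAP, CH2Cl2, 0 °C → rt) to give the mixed diester ent-copalyl 2-(trimethylsilyl)ethyl malonate F2. Fluoride-induced β-elimination of the silylethyl group (TBAF, THF, 0 °C → rt, then work-up at pH 3–4) releases the free acid 5.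

Second is step 1. The free acid first forms a poorly soluble lithium carboxylate that may reduce sluggishly. Forcing the reaction at reflux risks hydroalumination of the allylic alkoxide (giving the 13,14-dihydro alcohol) or erosion of the 13E geometry. The fallback sets out from 1 and comes back at 2. The acid is O-methylated (MeI, K2CO3, DMF, rt) to methyl copalate F3, and the ester is then reduced with the electrophilic hydride DIBAL-H (2.5 equiv, CH2Cl2, −78 °C, Rochelle-salt work-up). This reagent gives clean 1,2-reduction of the enoate to ent-copalol 2.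

**Further compounds**
F1 | step 2 | 2-(trimethylsilyl)ethyl hydrogen malonate | C[Si](C)(C)CCOC(=O)CC(=O)O
F2 | step 2 | ent-copalyl 2-(trimethylsilyl)ethyl malonate | C=C1CC[C@@H]2C(C)(C)CCC[C@@]2(C)[C@@H]1CC/C(C)=C/COC(=O)CC(=O)OCC[Si](C)(C)C
F3 | step 1 | methyl copalate (methyl ent-labda-8(17),13E-dien-15-oate) | C=C1CC[C@@H]2C(C)(C)CCC[C@@]2(C)[C@@H]1CC/C(C)=C/C(=O)OC
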